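**Retrosynthetic overview**
1. The pyranone ring C is opened to a methyl 2-(2-oxoheptyl)benzoate, which comes from lateral lithiation of the ring A C-methyl group of an orsellinate diaryl ether and acylation with a hexanoyl unit.
2. The plan rests on ring B (C1'–C6'): C1' carries the ether oxygen to ring A, C2' next to it a free hydroxyl, C4' (meta to that hydroxyl) a methyl ether, and C6' the pentyl chain. A vinylketene whose alkene terminus already bears the ring A oxygen gives exactly this pattern with methoxyacetylene, so no aryl–oxygen coupling and no selective O-methylation is needed.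
3. Ring B is cut into methoxyacetylene (C3', C4') and an aryloxy-substituted alkenyl diazo ketone (C1', C2', C5', C6'). The diazo ketone is assembled from methyl orsellinate and allyl heptanoate by formylation, enol tosylation, addition–elimination, deallylation and diazomethane acylation.
4. Ring order: ring A is bought, ring B is built by benzannulation (step 8), ring C is closed last by enol lactonization (step 12).

Key step: step 8

Remark: the target is achiral. The heptanoate is carried as its commercial allyl ester instead of a simple alkyl ester, so that it can be cleaved by zerovalent palladium without touching the methyl benzoate or the base-sensitive β-aryloxyacrylate.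

**Step 1**
Reactants: 1 methyl orsellinate (methyl 2,4-dihydroxy-6-methylbenzoate)
Product: 2 methyl 2-hydroxy-4-(methoxymethoxy)-6-methylbenzoate
Conditions: MOMCl (1.05 equiv), iPr2NEt, CH2Cl2, 0 °C
Reagents that add atoms: chloromethyl methyl ether, COCCl
Why: O-alkylation to the MOM acetal should occur at the free, more acidic C4 hydroxyl para to the ester, because the C2 hydroxyl is held in a hydrogen bond to the ester carbonyl.

**Step 2**
Reactants: 3 allyl heptanoate (prop-2-en-1-yl heptanoate)
Product: 4 prop-2-en-1-yl 2-formylheptanoate (racemic, in equilibrium with its hydroxymethylene enol)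
Conditions: TiCl4, Et3N, HCO2Me (excess), CH2Cl2, 0 °C
Reagents that add atoms: methyl formate, COC=O
Why: Titanium-mediated crossed Claisen condensation (α-formylation of an ester); the product is held as a titanium chelate of its enolate, which should prevent self-condensation.

**Step 3**
Reactants: 4 prop-2-en-1-yl 2-formylheptanoate
Product: 5 prop-2-en-1-yl (2E)-3-{[(4-methylphenyl)sulfonyl]oxy}-2-pentylprop-2-enoate
Conditions: TsCl, N-methylimidazole, Et3N, MeCN, 0 °C
Reagents that add atoms: p-toluenesulfonyl chloride, Cc1ccc(cc1)S(Cl)(=O)=O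
Why: O-sulfonylation of the enol through the N-sulfonylimidazolium salt; an amine base without a chelating metal should favour the E enol tosylate, and the geometry is not critical because the next step can converge on the more stable E ether.

**Step 4**
Reactants: 2 methyl 2-hydroxy-4-(methoxymethoxy)-6-methylbenzoate; 5 prop-2-en-1-yl (2E)-3-{[(4-methylphenyl)sulfonyl]oxy}-2-pentylprop-2-enoate
Product: 6 prop-2-en-1-yl (2E)-3-[2-(methoxycarbonyl)-5-(methoxymethoxy)-3-methylphenoxy]-2-pentylprop-2-enoate
Conditions: Cs2CO3, MeCN, 20 → 50 °C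
Reagents that add atoms: none
Why: Addition–elimination (nucleophilic vinylic substitution) of the cesium phenoxide at the unhindered β-carbon of the β-sulfonyloxy acrylate, with loss of tosylate; retention and thermodynamic preference should both give the E aryl enol ether (aryloxy trans to the ester).

**Step 5**
Reactants: 6 prop-2-en-1-yl (2E)-3-[2-(methoxycarbonyl)-5-(methoxymethoxy)-3-methylphenoxy]-2-pentylprop-2-enoate
Product: 7 (2E)-3-[2-(methoxycarbonyl)-5-(methoxymethoxy)-3-methylphenoxy]-2-pentylprop-2-enoic acid
Conditions: Pd(PPh3)4 (cat.), TolSO2Na, THF/MeOH, 20 °C; then cold dilute aq. HCl to pH 3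
Reagents that add atoms: none
Why: Tsuji–Trost deallylation, in which zerovalent palladium ionizes the allyl ester and the soft sulfinate takes the allyl group; the conditions are neutral, so the methyl benzoate, the MOM ether and the aryloxyacrylate (prone to hydroxide or amine exchange) should be left alone.

**Step 6**
Reactants: 7 (2E)-3-[2-(methoxycarbonyl)-5-(methoxymethoxy)-3-methylphenoxy]-2-pentylprop-2-enoic acid
Product: 9 methyl 2-{[(1E)-2-(diazoacetyl)hept-1-en-1-yl]oxy}-4-(methoxymethoxy)-6-methylbenzoate, via acid chloride 8 (not isolated)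
Conditions: 1-chloro-N,N,2-trimethylprop-1-en-1-amine, CH2Cl2, 0 → 20 °C; then added to CH2N2 (3.5 equiv), Et2O, 0 °C
Reagents that add atoms: diazomethane, C=[N+]=[N-]
Why: Neutral acid chloride formation with the Ghosez reagent (which supplies the chlorine of 8) followed by Arndt–Eistert-type acylation of diazomethane, whose excess removes HCl; the push–pull, trisubstituted alkene should be a poor dipolarophile, so pyrazoline formation is not expected to compete.

**Step 7**
Reactants: 10 chloroacetaldehyde dimethyl acetal (2-chloro-1,1-dimethoxyethane)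
Product: 12 methoxyacetylene (methoxyethyne), via sodium methoxyacetylide 11 (not isolated)
Conditions: NaNH2 (3 equiv), liq. NH3, −33 °C; evaporate NH3; sat. aq. NaCl, −70 → 40 °C, distil into a −78 °C trap (bp about 23 °C), use as a cold ClCH2CH2Cl solution
Reagents that add atoms: none
Why: Two successive base-induced eliminations (methanol, then HCl) and deprotonation give the sodium acetylide, which water protonates; this is the standard preparation of the lower alkoxyacetylenes.

**Step 8**
Reactants: 9 methyl 2-{[(1E)-2-(diazoacetyl)hept-1-en-1-yl]oxy}-4-(methoxymethoxy)-6-methylbenzoate; 12 methoxyacetylene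
Product: 17 methyl 2-(2-hydroxy-4-methoxy-6-pentylphenoxy)-4-(methoxymethoxy)-6-methylbenzoate, via vinylketene 13 (not isolated), via vinylcyclobutenone 14 (not isolated), via dienylketene 15 (not isolated), via cyclohexadienone 16 (not isolated)
Conditions: hν (λ > 300 nm, Pyrex, medium-pressure Hg lamp), 12 (3 equiv), degassed ClCH2CH2Cl, 20 °C, sealed vessel; then 80 °C
Reagents that add atoms: none
Why: Light expels N2 from 9 and the alkenyl group shifts to the former diazo carbon (photochemical Wolff rearrangement, making C5'–C6') to give the (2-aryloxyvinyl)ketene 13; its ketene C=C adds methoxyacetylene in a (2+2) cycloaddition that joins the ketene carbonyl carbon to the unsubstituted alkyne carbon (C2'–C3') and the ketene α-carbon to the methoxy-bearing carbon (C4'–C5'), giving cyclobutenone 14. Four-electron electrocyclic ring opening of 14, by light or on heating, gives dienylketene 15, and ring B is closed by a thermal disrotatory six-electron electrocyclization of the ketene carbon onto the aryloxy-bearing alkene terminus (C1'–C2'); tautomerization of dienone 16 gives the phenol. The closest known reaction is the Danheiser benzannulation in its second-generation form, from α,β-unsaturated α'-diazo ketones and alkoxy- or siloxyalkynes, which gives resorcinol monoethers. No stereocenter is created, since the sp3 centres of 14 and 16 are lost on aromatization. The step needs regioselectivity in the cycloaddition, which the polarization of the ynol ether secures by placing the methoxy carbon meta to the new hydroxyl. It also needs a terminus that can cyclize: the E enol ether turns the aryloxy group outward, the reversible ring opening supplies the cyclizable dienylketene geometry, and irradiation above 300 nm addresses the diazo ketone and not the benzoate chromophore.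

**Step 9**
Reactants: 17 methyl 2-(2-hydroxy-4-methoxy-6-pentylphenoxy)-4-(methoxymethoxy)-6-methylbenzoate
Product: 18 methyl 2-[4-methoxy-2-(methoxymethoxy)-6-pentylphenoxy]-4-(methoxymethoxy)-6-methylbenzoate
Conditions: MOMCl, iPr2NEt, Bu4NI (cat.), CH2Cl2, 0 → 40 °C
Reagents that add atoms: chloromethyl methyl ether, COCCl
Why: O-alkylation of the C2' phenol to its MOM acetal; the weak amine base keeps the phenoxide concentration low, so attack on the hindered neighbouring ester (seven-membered lactone) should not compete.

**Step 10**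
Reactants: 19 hexanoyl chloride
Product: 20 N-methoxy-N-methylhexanamide
Conditions: MeNHOMe·HCl, Et3N (2.2 equiv), CH2Cl2, 0 °C
Reagents that add atoms: N,O-dimethylhydroxylamine hydrochloride, CNOC.Cl
Why: Schotten–Baumann-type N-acylation gives the Weinreb amide, the acylating agent that stops cleanly at the ketone stage in the next step.

**Step 11**
Reactants: 18 methyl 2-[4-methoxy-2-(methoxymethoxy)-6-pentylphenoxy]-4-(methoxymethoxy)-6-methylbenzoate; 20 N-methoxy-N-methylhexanamide
Product: 23 methyl 2-[4-methoxy-2-(methoxymethoxy)-6-pentylphenoxy]-4-(methoxymethoxy)-6-(2-oxoheptyl)benzoate, via benzyllithium 21 (not isolated), via tetrahedral adduct 22 (not isolated)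
Conditions: LiN(iPr)2 (1.3 equiv), THF, −78 °C; then 20 (1.5 equiv), −78 → −40 °C; AcOH, −78 °C
Reagents that add atoms: none
Why: Lateral (benzylic) lithiation of the ortho-toluate gives an anion stabilized as the extended ester enolate, and Weinreb acylation stops at the chelated tetrahedral adduct, so the acidic ketone appears only on quench and neither quenches the anion nor adds a second time.

**Step 12**
Reactants: 23 methyl 2-[4-methoxy-2-(methoxymethoxy)-6-pentylphenoxy]-4-(methoxymethoxy)-6-(2-oxoheptyl)benzoate
Product: 25 6-hydroxy-8-(2-hydroxy-4-methoxy-6-pentylphenoxy)-3-pentyl-1H-isochromen-1-one (target), via bis-phenol keto ester 24 (not isolated)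
Conditions: 3 M aq. HCl, MeOH/THF, 50 °C; then evaporate, TsOH·H2O (cat.), PhMe, 100 °C
Reagents that add atoms: none
Why: Acid hydrolysis removes both MOM acetals (methanol holds the released formaldehyde as its acetal, away from the electron-rich ring B), and acid-catalysed enol lactonization of the benzylic ketone onto the neighbouring methyl ester, with loss of methanol, should close the six-membered pyranone ring C.

**Compound list**
1 | methyl orsellinate (methyl 2,4-dihydroxy-6-methylbenzoate) | COC(=O)c1c(C)cc(O)cc1O | starting material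
2 | methyl 2-hydroxy-4-(methoxymethoxy)-6-methylbenzoate | COC(=O)c1c(C)cc(OCOC)cc1O | intermediate
3 | allyl heptanoate (prop-2-en-1-yl heptanoate) | CCCCCCC(=O)OCC=C | starting material
4 | prop-2-en-1-yl 2-formylheptanoate (racemic, enolizable) | CCCCCC(C=O)C(=O)OCC=C | intermediate
5 | prop-2-en-1-yl (2E)-3-{[(4-methylphenyl)sulfonyl]oxy}-2-pentylprop-2-enoate | CCCCC/C(=C\OS(=O)(=O)c1ccc(C)cc1)C(=O)OCC=C | intermediate
6 | prop-2-en-1-yl (2E)-3-[2-(methoxycarbonyl)-5-(methoxymethoxy)-3-methylphenoxy]-2-pentylprop-2-enoate | CCCCC/C(=C\Oc1cc(OCOC)cc(C)c1C(=O)OC)C(=O)OCC=C | intermediate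
7 | (2E)-3-[2-(methoxycarbonyl)-5-(methoxymethoxy)-3-methylphenoxy]-2-pentylprop-2-enoic acid | CCCCC/C(=C\Oc1cc(OCOC)cc(C)c1C(=O)OC)C(=O)O | intermediate
8 | (2E)-3-[2-(methoxycarbonyl)-5-(methoxymethoxy)-3-methylphenoxy]-2-pentylprop-2-enoyl chloride (not isolated) | CCCCC/C(=C\Oc1cc(OCOC)cc(C)c1C(=O)OC)C(=O)Cl | intermediate
9 | methyl 2-{[(1E)-2-(diazoacetyl)hept-1-en-1-yl]oxy}-4-(methoxymethoxy)-6-methylbenzoate | CCCCC/C(=C\Oc1cc(OCOC)cc(C)c1C(=O)OC)C(=O)C=[N+]=[N-] | intermediate
10 | chloroacetaldehyde dimethyl acetal (2-chloro-1,1-dimethoxyethane) | COC(CCl)OC | starting material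
11 | sodium methoxyacetylide (not isolated) | COC#[C-].[Na+] | intermediate
12 | methoxyacetylene (methoxyethyne) | COC#C | intermediate
13 | methyl 4-(methoxymethoxy)-2-methyl-6-{[(1E)-4-oxo-2-pentylbuta-1,3-dien-1-yl]oxy}benzoate, the vinylketene (not isolated) | CCCCC/C(=C\Oc1cc(OCOC)cc(C)c1C(=O)OC)C=C=O | intermediate
14 | methyl 2-{[(1E)-2-(2-methoxy-4-oxocyclobut-2-en-1-yl)hept-1-en-1-yl]oxy}-4-(methoxymethoxy)-6-methylbenzoate, racemic (not isolated) | CCCCC/C(=C\Oc1cc(OCOC)cc(C)c1C(=O)OC)C1C(=O)C=C1OC | intermediate
15 | methyl 2-{[(1E,3E)-4-methoxy-6-oxo-2-pentylhexa-1,3,5-trien-1-yl]oxy}-4-(methoxymethoxy)-6-methylbenzoate, the dienylketene (not isolated) | O=C=C/C(OC)=C\C(CCCCC)=C\Oc1cc(OCOC)cc(C)c1C(=O)OC | intermediate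
16 | methyl 2-[(4-methoxy-6-oxo-2-pentylcyclohexa-2,4-dien-1-yl)oxy]-4-(methoxymethoxy)-6-methylbenzoate, racemic (not isolated) | CCCCCC1=CC(OC)=CC(=O)C1Oc1cc(OCOC)cc(C)c1C(=O)OC | intermediate
17 | methyl 2-(2-hydroxy-4-methoxy-6-pentylphenoxy)-4-(methoxymethoxy)-6-methylbenzoate | COC(=O)c1c(C)cc(OCOC)cc1Oc1c(O)cc(OC)cc1CCCCC | intermediate
18 | methyl 2-[4-methoxy-2-(methoxymethoxy)-6-pentylphenoxy]-4-(methoxymethoxy)-6-methylbenzoate | COC(=O)c1c(C)cc(OCOC)cc1Oc1c(OCOC)cc(OC)cc1CCCCC | intermediate
19 | hexanoyl chloride | CCCCCC(=O)Cl | starting material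
20 | N-methoxy-N-methylhexanamide | CCCCCC(=O)N(C)OC | intermediate
21 | {2-(methoxycarbonyl)-3-[4-methoxy-2-(methoxymethoxy)-6-pentylphenoxy]-5-(methoxymethoxy)phenyl}methyllithium (not isolated) | [Li]Cc1cc(OCOC)cc(Oc2c(OCOC)cc(OC)cc2CCCCC)c1C(=O)OC | intermediate
22 | lithium alkoxide of the N-methoxy-N-methyl hemiaminal formed from 21 and 20, racemic (not isolated) | CCCCCC(O[Li])(Cc1cc(OCOC)cc(Oc2c(OCOC)cc(OC)cc2CCCCC)c1C(=O)OC)N(C)OC | intermediate
23 | methyl 2-[4-methoxy-2-(methoxymethoxy)-6-pentylphenoxy]-4-(methoxymethoxy)-6-(2-oxoheptyl)benzoate | CCCCCC(=O)Cc1cc(OCOC)cc(Oc2c(OCOC)cc(OC)cc2CCCCC)c1C(=O)OC | intermediate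
24 | methyl 4-hydroxy-2-(2-hydroxy-4-methoxy-6-pentylphenoxy)-6-(2-oxoheptyl)benzoate (not isolated) | CCCCCC(=O)Cc1cc(O)cc(Oc2c(O)cc(OC)cc2CCCCC)c1C(=O)OC | intermediate
25 | 6-hydroxy-8-(2-hydroxy-4-methoxy-6-pentylphenoxy)-3-pentyl-1H-isochromen-1-one | CCCCCc1cc2cc(O)cc(Oc3c(O)cc(OC)cc3CCCCC)c2c(=O)o1 | target

**Step count**
Total: 12 steps. Longest linear sequence: 9 steps (3 → 4 → 5 → 6 → 7 → 9 → 17 → 18 → 23 → 25; steps 2, 3, 4, 5, 6, 8, 9, 11, 12).

**Steps most likely to fail**

Step 8. The aryl enol ether and benzoate chromophores may degrade under irradiation. The ketene may be lost by dimerization or by acylating the product phenol before the volatile alkyne captures it. The vinylogous-ester cyclobutenone may open only slowly. The fallback generates the same ketene in the dark and sets out from 9. A silver-catalysed Wolff rearrangement in wet solvent (AgO2CPh cat., Et3N, THF/H2O, 20 °C, dark) should give the homologous acid (3E)-4-[2-(methoxycarbonyl)-5-(methoxymethoxy)-3-methylphenoxy]-3-pentylbut-3-enoic acid F1. 1-Chloro-N,N,2-trimethylprop-1-en-1-amine in CH2Cl2 converts it into (3E)-4-[2-(methoxycarbonyl)-5-(methoxymethoxy)-3-methylphenoxy]-3-pentylbut-3-enoyl chloride F2. Slow addition of Et3N to F2 and excess 12 at 0 → 20 °C dehydrochlorinates F2 at its α-carbon to vinylketene 13, which is trapped as cyclobutenone 14 (the known ketene–alkoxyacetylene cycloaddition). Heating in PhMe at 80–100 °C then carries 14 through 15 and 16. The fallback comes back to the route at 17.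

Step 4. The phenoxide may attack sulfur instead of carbon, transferring the sulfonyl group to the phenol and returning the formyl ester enolate. The fallback replaces the sulfonate by a vinylogous acid chloride, which has no such pathway, and sets out from 4. Oxalyl chloride and DMF in CH2Cl2 at 0 °C (Vilsmeier-type chlorination of the hydroxymethylene tautomer) should give prop-2-en-1-yl 3-chloro-2-pentylprop-2-enoate F3 as an E/Z mixture. Addition–elimination of phenol 2 (K2CO3, DMF, 50 °C) should converge on the E ether. The fallback comes back at 6.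

Step 11. Proton transfer from the enolizable amide to the benzylic anion may return 18, and the anion may condense with the ester of a second molecule. The fallback uses a more electrophilic, non-acylating partner and sets out from 21, generated as in step 11. Addition to hexanal at −78 °C and a cold AcOH quench (to keep the hindered ester from lactonizing) should give methyl 2-(2-hydroxyheptyl)-6-[4-methoxy-2-(methoxymethoxy)-6-pentylphenoxy]-4-(methoxymethoxy)benzoate F4 (racemic). Dess–Martin periodinane with NaHCO3 in CH2Cl2 oxidizes the alcohol to the ketone. The fallback comes back at 23.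

**Further compounds**
F1 | step 8 | (3E)-4-[2-(methoxycarbonyl)-5-(methoxymethoxy)-3-methylphenoxy]-3-pentylbut-3-enoic acid | CCCCC/C(=C\Oc1cc(OCOC)cc(C)c1C(=O)OC)CC(=O)O
F2 | step 8 | (3E)-4-[2-(methoxycarbonyl)-5-(methoxymethoxy)-3-methylphenoxy]-3-pentylbut-3-enoyl chloride | CCCCC/C(=C\Oc1cc(OCOC)cc(C)c1C(=O)OC)CC(=O)Cl
F3 | step 4 | prop-2-en-1-yl 3-chloro-2-pentylprop-2-enoate (E/Z mixture) | CCCCCC(=CCl)C(=O)OCC=C
F4 | step 11 | methyl 2-(2-hydroxyheptyl)-6-[4-methoxy-2-(methoxymethoxy)-6-pentylphenoxy]-4-(methoxymethoxy)benzoate (racemic) | CCCCCC(O)Cc1cc(OCOC)cc(Oc2c(OCOC)cc(OC)cc2CCCCC)c1C(=O)OC
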